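## Retrosynthetic overview
1. The enone comes from oxidation of the C10 allylic alcohol. The seven-membered ring B is closed last by ring-closing metathesis (C8=C9) of a cyclopentane that carries a C10 vinyl carbinol and, trans to it, a C6 methallyl carbinol ester.
2. Key disconnection C6–C7: intermolecular carbonyl methallylation of the C5 β-hydroxy aldehyde (C13 fragment) with methallylindium (C4 fragment), chelate-controlled by the free C4–OH. The ester comes from 3,4,5-trimethoxybenzoyl chloride.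
3. The C10 vinyl carbinol derives from CHO, CH2OH and CO2H, and the acid from a phenyl group (RuO4). The C4 carbinol comes from isopropenylcerium addition to a cyclopentanone, then H2.
4. The C5–C6 bond comes from a formaldehyde aldol of the α′-enolate of (R)-4-methyl-4-phenylcyclopent-2-enone.
5. The C1 quaternary centre comes from Pd/PyOx conjugate arylation of 3-methylcyclopent-2-enone, whose ring is the five-membered ring A and is present from the start.

Locants C1–C10 are the daucane locants of the target: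
- C1: quaternary carbon bearing CH3
- C2/C3: ring CH2
- C4: carbinol carbon (OH, i-Pr)
- C5: ring-fusion CH
- C6: ester carbinol
- C7: CH2
- C8(CH3)=C9H: the ring olefin
- C10: ketone

β is the face of the C1 methyl group. TBS = tert-butyldimethylsilyl.

Assumption 1: the roughly 91% ee from step 1 is raised to >99% ee by recrystallising the carboxylic acid of step 8, if needed as its 1-phenylethylamine salt (amine enantiomer chosen to crystallise with 14).
Assumption 2: the C10 carbinol centre made in step 11 is carried as a mixture of epimers, is left undefined in the SMILES, and is erased in step 19.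

## Route

Step 1
Reactants: 1 3-methylcyclopent-2-en-1-one; 2 phenylboronic acid
Product: 3 (S)-3-methyl-3-phenylcyclopentan-1-one
Conditions: Pd(OCOCF3)2 (5 mol %), (R)-t-BuPyOx (6 mol %), NH4PF6 (30 mol %), H2O (5 equiv), ClCH2CH2Cl, 40 °C
Reagents that add atoms: phenylboronic acid (2), OB(O)c1ccccc1
Why: Palladium-catalysed asymmetric conjugate addition (Michael-type 1,4-arylation) in which the aryl–palladium–PyOx complex inserts into one enone face only; since the (S)-ligand is known to give the (R)-ketones, the (R)-ligand sets C1 as (S) in about 91% ee, with phenyl serving as bulky control element and masked carboxyl group.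

Step 2
Reactants: 3 (S)-3-methyl-3-phenylcyclopentan-1-one
Product: 4 (R)-4-methyl-4-phenylcyclopent-2-en-1-one
Conditions: IBX (2 equiv), DMSO/toluene (1:2), 75 °C
Reagents that add atoms: none
Why: IBX dehydrogenation of a ketone to an enone, in which only the C2–C3 bond can be desaturated because C1 bears no hydrogen, so the stereocentre is untouched (the descriptor changes by priority only) and C5 is left as the sole enolisable position.

Step 3
Reactants: 4 (R)-4-methyl-4-phenylcyclopent-2-en-1-one; 5 formaldehyde (monomer gas cracked from paraformaldehyde)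
Product: 7 (4S,5S)-5-(hydroxymethyl)-4-methyl-4-phenylcyclopent-2-en-1-one, via lithium dienolate 6 (not isolated)
Conditions: LiN(i-Pr)2 (1.1 equiv), THF, −78 °C; CH2O (g), −78 °C; AcOH (1.2 equiv), −78 °C
Reagents that add atoms: formaldehyde (5), C=O
Why: Crossed aldol addition of a preformed kinetic lithium enolate to non-enolisable formaldehyde, in which the flat cross-conjugated dienolate is attacked anti to the phenyl group on C1 and so sets C5 with CH2OH trans to phenyl and cis to methyl, which is also the thermodynamically preferred epimer.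

Step 4
Reactants: 7 (4S,5S)-5-(hydroxymethyl)-4-methyl-4-phenylcyclopent-2-en-1-one
Product: 8 (4S,5S)-5-{[(TBS)oxy]methyl}-4-methyl-4-phenylcyclopent-2-en-1-one
Conditions: TBSCl, imidazole, DMF, 0 °C to rt
Reagents that add atoms: tert-butyldimethylsilyl chloride, CC(C)(C)[Si](C)(C)Cl
Why: Standard silyl ether protection of the primary alcohol stops retro-aldol loss of formaldehyde and dehydration to the exocyclic enone, and the group survives hydrogenation, organometal addition and borane.

Step 5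
Reactants: 8 (4S,5S)-5-{[(TBS)oxy]methyl}-4-methyl-4-phenylcyclopent-2-en-1-one
Product: 9 (2S,3S)-2-{[(TBS)oxy]methyl}-3-methyl-3-phenylcyclopentan-1-one
Conditions: H2 (1 atm), 10% Pd/C, EtOAc, rt
Reagents that add atoms: none
Why: Heterogeneous catalytic hydrogenation reduces only the conjugated C2=C3 bond, whose regiochemical blocking role is finished, while arene, ketone and silyl ether are inert and no stereocentre is formed or lost.

Step 6
Reactants: 9 (2S,3S)-2-{[(TBS)oxy]methyl}-3-methyl-3-phenylcyclopentan-1-one; 10 isopropenylmagnesium bromide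
Product: 12 (1S,2S,3S)-2-{[(TBS)oxy]methyl}-3-methyl-3-phenyl-1-(prop-1-en-2-yl)cyclopentan-1-ol, via isopropenylcerium dichloride 11 (not isolated)
Conditions: anhydrous CeCl3 (3 equiv), CH2=C(CH3)MgBr (3 equiv), THF, −78 °C, 1 h; then 9, −78 to 0 °C; aq NH4Cl
Reagents that add atoms: isopropenylmagnesium bromide (10), CC(=C)[Mg]Br
Why: Imamoto organocerium 1,2-addition, in which the oxophilic, barely basic reagent adds to the hindered β-silyloxy ketone without enolisation, elimination or hydride transfer and enters on the α-face, anti to the adjacent C5 side chain and the pseudoaxial C1 methyl, so the C4 hydroxyl ends up β and cis to C6 (descriptor S here only because isopropenyl outranks C5).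

Step 7
Reactants: 12 (1S,2S,3S)-2-{[(TBS)oxy]methyl}-3-methyl-3-phenyl-1-(prop-1-en-2-yl)cyclopentan-1-ol
Product: 13 (1R,2S,3S)-2-{[(TBS)oxy]methyl}-3-methyl-3-phenyl-1-(propan-2-yl)cyclopentan-1-ol
Conditions: H2 (1 atm), 10% Pd/C, EtOAc, rt
Reagents that add atoms: none
Why: Catalytic hydrogenation of the 1,1-disubstituted olefin turns isopropenyl into isopropyl without creating a stereocentre (C4 only changes descriptor to R), and neutral EtOAc keeps the silyl ether and the tertiary C–O bond intact.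

Step 8
Reactants: 13 (1R,2S,3S)-2-{[(TBS)oxy]methyl}-3-methyl-3-phenyl-1-(propan-2-yl)cyclopentan-1-ol
Product: 14 (1S,2S,3R)-2-{[(TBS)oxy]methyl}-3-hydroxy-1-methyl-3-(propan-2-yl)cyclopentane-1-carboxylic acid
Conditions: RuCl3·xH2O (5 mol %), NaIO4 (16 equiv), EtOAc/MeCN/H2O (2:2:3), rt, 24 h
Reagents that add atoms: sodium periodate, [Na+].[O-]I(=O)(=O)=O; water, O
Why: Ruthenium tetroxide degradation of an arene to a carboxylic acid (Sharpless conditions), in which RuO4 attacks the π-system far faster than saturated C–H bonds, the tertiary alcohol cannot be oxidised, and C1 keeps its configuration because the C1–C(ipso) bond is retained as C1–C10.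

Step 9
Reactants: 14 (1S,2S,3R)-2-{[(TBS)oxy]methyl}-3-hydroxy-1-methyl-3-(propan-2-yl)cyclopentane-1-carboxylic acid
Product: 15 (1R,2S,3S)-2-{[(TBS)oxy]methyl}-3-(hydroxymethyl)-3-methyl-1-(propan-2-yl)cyclopentan-1-ol
Conditions: BH3·THF (3 equiv), THF, 0 °C to rt; MeOH
Reagents that add atoms: none
Why: Chemoselective borane reduction of a carboxylic acid through its acyloxyborane works at room temperature even at a neopentyl position and spares the silyl ether, which hot LiAlH4 might not.

Step 10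
Reactants: 15 (1R,2S,3S)-2-{[(TBS)oxy]methyl}-3-(hydroxymethyl)-3-methyl-1-(propan-2-yl)cyclopentan-1-ol
Product: 16 (1S,2S,3R)-2-{[(TBS)oxy]methyl}-3-hydroxy-1-methyl-3-(propan-2-yl)cyclopentane-1-carbaldehyde
Conditions: Dess–Martin periodinane, pyridine, CH2Cl2, 0 °C to rt
Reagents that add atoms: none
Why: Dess–Martin oxidation under buffered conditions stops at the non-enolisable neopentyl aldehyde, and the tertiary alcohol cannot react.

Step 11
Reactants: 16 (1S,2S,3R)-2-{[(TBS)oxy]methyl}-3-hydroxy-1-methyl-3-(propan-2-yl)cyclopentane-1-carbaldehyde; 17 vinylmagnesium bromide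
Product: 18 (1R,2S,3S)-2-{[(TBS)oxy]methyl}-3-(1-hydroxyprop-2-en-1-yl)-3-methyl-1-(propan-2-yl)cyclopentan-1-ol (C10 epimers)
Conditions: CH2=CHMgBr (3 equiv), THF, −78 to 0 °C; aq NH4Cl
Reagents that add atoms: vinylmagnesium bromide (17), C=C[Mg]Br
Why: Grignard 1,2-addition to the aldehyde (one equivalent is consumed by the free tertiary OH) installs C9 and the metathesis terminus, and the uncontrolled C10 carbinol centre does not matter because it becomes the ketone in step 19.

Step 12
Reactants: 18 (1R,2S,3S)-2-{[(TBS)oxy]methyl}-3-(1-hydroxyprop-2-en-1-yl)-3-methyl-1-(propan-2-yl)cyclopentan-1-ol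
Product: 19 (1R,2S,3S)-3-{1-[(TBS)oxy]prop-2-en-1-yl}-2-{[(TBS)oxy]methyl}-3-methyl-1-(propan-2-yl)cyclopentan-1-ol
Conditions: TBSOTf (1.2 equiv), 2,6-lutidine, CH2Cl2, −78 to −20 °C
Reagents that add atoms: tert-butyldimethylsilyl triflate, CC(C)(C)[Si](C)(C)OS(=O)(=O)C(F)(F)F
Why: Silyl triflate protection at low temperature distinguishes the secondary allylic alcohol from the far more hindered tertiary C4 alcohol, which must stay free as the chelating group of step 15.

Step 13
Reactants: 19 (1R,2S,3S)-3-{1-[(TBS)oxy]prop-2-en-1-yl}-2-{[(TBS)oxy]methyl}-3-methyl-1-(propan-2-yl)cyclopentan-1-ol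
Product: 20 (1R,2S,3S)-3-{1-[(TBS)oxy]prop-2-en-1-yl}-2-(hydroxymethyl)-3-methyl-1-(propan-2-yl)cyclopentan-1-ol
Conditions: camphorsulfonic acid (10 mol %), MeOH/CH2Cl2 (1:1), 0 °C
Reagents that add atoms: none
Why: Acid-catalysed methanolysis of silyl ethers is governed by steric access, so the primary C6 ether is cleaved well before the neopentyl secondary C10 ether.

Step 14
Reactants: 20 (1R,2S,3S)-3-{1-[(TBS)oxy]prop-2-en-1-yl}-2-(hydroxymethyl)-3-methyl-1-(propan-2-yl)cyclopentan-1-ol
Product: 21 (1R,2R,5S)-5-{1-[(TBS)oxy]prop-2-en-1-yl}-2-hydroxy-5-methyl-2-(propan-2-yl)cyclopentane-1-carbaldehyde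
Conditions: Dess–Martin periodinane, pyridine, CH2Cl2, 0 °C; used crude
Reagents that add atoms: none
Why: Buffered Dess–Martin oxidation gives the β-hydroxy aldehyde without acid or base strong enough for retro-aldol, dehydration or C5 epimerisation, and the present epimer, with CHO trans to both large neighbours, is in any case the stable one.

Step 15 (key step)
Reactants: 21 (1R,2R,5S)-5-{1-[(TBS)oxy]prop-2-en-1-yl}-2-hydroxy-5-methyl-2-(propan-2-yl)cyclopentane-1-carbaldehyde; 22 3-bromo-2-methylprop-1-ene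
Product: 24 (1R,2S,3S)-3-{1-[(TBS)oxy]prop-2-en-1-yl}-2-[(1S)-1-hydroxy-3-methylbut-3-en-1-yl]-3-methyl-1-(propan-2-yl)cyclopentan-1-ol, via methallylindium dibromide 23 (not isolated)
Conditions: In powder (2 equiv), 22 (3 equiv), THF/H2O (2:1), rt
Reagents that add atoms: 3-bromo-2-methylprop-1-ene (22), CC(=C)CBr
Why: Barbier-type intermolecular carbonyl allylation in which trivalent indium ties the free C4 hydroxyl and the aldehyde oxygen into a six-membered chelate cis-fused to the cyclopentane, C1 and its β-methyl block one carbonyl face, and methallyl transfer from the H5 side forms C6–C7 and sets C6 as (S).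

Step 16
Reactants: 24 (1R,2S,3S)-3-{1-[(TBS)oxy]prop-2-en-1-yl}-2-[(1S)-1-hydroxy-3-methylbut-3-en-1-yl]-3-methyl-1-(propan-2-yl)cyclopentan-1-ol; 25 3,4,5-trimethoxybenzoyl chloride
Product: 26 (1S)-1-[(1S,2R,5S)-5-{1-[(TBS)oxy]prop-2-en-1-yl}-2-hydroxy-5-methyl-2-(propan-2-yl)cyclopentyl]-3-methylbut-3-en-1-yl 3,4,5-trimethoxybenzoate
Conditions: 25 (2 equiv), Et3N (3 equiv), DMAP (0.3 equiv), CH2Cl2, rt to 40 °C
Reagents that add atoms: 3,4,5-trimethoxybenzoyl chloride (25), COc1cc(C(=O)Cl)cc(OC)c1OC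
Why: DMAP-catalysed acyl transfer esterifies the secondary C6 alcohol with retention, and the tertiary C4 alcohol is too hindered to compete.

Step 17
Reactants: 26 (1S)-1-[(1S,2R,5S)-5-{1-[(TBS)oxy]prop-2-en-1-yl}-2-hydroxy-5-methyl-2-(propan-2-yl)cyclopentyl]-3-methylbut-3-en-1-yl 3,4,5-trimethoxybenzoate
Product: 27 (1S)-1-[(1S,2R,5S)-2-hydroxy-5-(1-hydroxyprop-2-en-1-yl)-5-methyl-2-(propan-2-yl)cyclopentyl]-3-methylbut-3-en-1-yl 3,4,5-trimethoxybenzoate (C10 epimers)
Conditions: HF·pyridine, pyridine, THF, 0 °C to rt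
Reagents that add atoms: none
Why: Fluoride-driven desilylation with buffered HF·pyridine removes the hindered secondary TBS group without touching the aryl ester, the olefins or the tertiary alcohol.

Step 18
Reactants: 27 (1S)-1-[(1S,2R,5S)-2-hydroxy-5-(1-hydroxyprop-2-en-1-yl)-5-methyl-2-(propan-2-yl)cyclopentyl]-3-methylbut-3-en-1-yl 3,4,5-trimethoxybenzoate
Product: 28 (3R,3aS,4S,8aS)-3,8-dihydroxy-6,8a-dimethyl-3-(propan-2-yl)-1,2,3,3a,4,5,8,8a-octahydroazulen-4-yl 3,4,5-trimethoxybenzoate (C10 epimers)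
Conditions: second-generation Grubbs catalyst (7 mol %), 1,4-benzoquinone (15 mol %), CH2Cl2 (2 mM), reflux
Reagents that add atoms: none
Why: Ring-closing metathesis in which the catalyst loads on the monosubstituted vinyl carbinol and closes onto the 1,1-disubstituted methallyl olefin, giving the ring-constrained trisubstituted C8=C9 bond and the trans-fused hydroazulene whose fusion was fixed in steps 1 and 3, while benzoquinone suppresses olefin isomerisation.

Step 19
Reactants: 28 (3R,3aS,4S,8aS)-3,8-dihydroxy-6,8a-dimethyl-3-(propan-2-yl)-1,2,3,3a,4,5,8,8a-octahydroazulen-4-yl 3,4,5-trimethoxybenzoate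
Product: 29 (3R,3aS,4S,8aS)-3-hydroxy-6,8a-dimethyl-8-oxo-3-(propan-2-yl)-1,2,3,3a,4,5,8,8a-octahydroazulen-4-yl 3,4,5-trimethoxybenzoate (target CNP0218356.1)
Conditions: Dess–Martin periodinane, pyridine, CH2Cl2, 0 °C to rt
Reagents that add atoms: none
Why: Dess–Martin oxidation of the only oxidisable alcohol (secondary, allylic) merges both C10 epimers into the β-methyl enone under neutral conditions that avoid vinylogous elimination of the C6 ester.

## Compound list
1 | 3-methylcyclopent-2-en-1-one | CC1=CC(=O)CC1 | starting material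
2 | phenylboronic acid | OB(O)c1ccccc1 | starting material
3 | (S)-3-methyl-3-phenylcyclopentan-1-one | c1ccccc1[C@@]2(C)CCC(=O)C2 | intermediate
4 | (R)-4-methyl-4-phenylcyclopent-2-en-1-one | c1ccccc1[C@@]2(C)C=CC(=O)C2 | intermediate
5 | formaldehyde (from paraformaldehyde) | C=O | starting material
6 | lithium (S)-3-methyl-3-phenylcyclopenta-1,4-dien-1-olate | c1ccccc1[C@@]2(C)C=CC(O[Li])=C2 | intermediate (not isolated)
7 | (4S,5S)-5-(hydroxymethyl)-4-methyl-4-phenylcyclopent-2-en-1-one | c1ccccc1[C@@]2(C)C=CC(=O)[C@@H]2CO | intermediate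
8 | (4S,5S)-5-{[(TBS)oxy]methyl}-4-methyl-4-phenylcyclopent-2-en-1-one | c1ccccc1[C@@]2(C)C=CC(=O)[C@@H]2CO[Si](C)(C)C(C)(C)C | intermediate
9 | (2S,3S)-2-{[(TBS)oxy]methyl}-3-methyl-3-phenylcyclopentan-1-one | c1ccccc1[C@@]2(C)CCC(=O)[C@@H]2CO[Si](C)(C)C(C)(C)C | intermediate
10 | isopropenylmagnesium bromide | CC(=C)[Mg]Br | starting material
11 | isopropenylcerium dichloride | CC(=C)[Ce](Cl)Cl | intermediate (not isolated)
12 | (1S,2S,3S)-2-{[(TBS)oxy]methyl}-3-methyl-3-phenyl-1-(prop-1-en-2-yl)cyclopentan-1-ol | c1ccccc1[C@@]2(C)CC[C@@](O)(C(C)=C)[C@@H]2CO[Si](C)(C)C(C)(C)C | intermediate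
13 | (1R,2S,3S)-2-{[(TBS)oxy]methyl}-3-methyl-3-phenyl-1-(propan-2-yl)cyclopentan-1-ol | c1ccccc1[C@@]2(C)CC[C@@](O)(C(C)C)[C@@H]2CO[Si](C)(C)C(C)(C)C | intermediate
14 | (1S,2S,3R)-2-{[(TBS)oxy]methyl}-3-hydroxy-1-methyl-3-(propan-2-yl)cyclopentane-1-carboxylic acid | OC(=O)[C@@]1(C)CC[C@@](O)(C(C)C)[C@@H]1CO[Si](C)(C)C(C)(C)C | intermediate
15 | (1R,2S,3S)-2-{[(TBS)oxy]methyl}-3-(hydroxymethyl)-3-methyl-1-(propan-2-yl)cyclopentan-1-ol | OC[C@@]1(C)CC[C@@](O)(C(C)C)[C@@H]1CO[Si](C)(C)C(C)(C)C | intermediate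
16 | (1S,2S,3R)-2-{[(TBS)oxy]methyl}-3-hydroxy-1-methyl-3-(propan-2-yl)cyclopentane-1-carbaldehyde | O=C[C@@]1(C)CC[C@@](O)(C(C)C)[C@@H]1CO[Si](C)(C)C(C)(C)C | intermediate
17 | vinylmagnesium bromide | C=C[Mg]Br | starting material
18 | (1R,2S,3S)-2-{[(TBS)oxy]methyl}-3-(1-hydroxyprop-2-en-1-yl)-3-methyl-1-(propan-2-yl)cyclopentan-1-ol (C10 epimers) | C=CC(O)[C@@]1(C)CC[C@@](O)(C(C)C)[C@@H]1CO[Si](C)(C)C(C)(C)C | intermediate
19 | (1R,2S,3S)-3-{1-[(TBS)oxy]prop-2-en-1-yl}-2-{[(TBS)oxy]methyl}-3-methyl-1-(propan-2-yl)cyclopentan-1-ol | C=CC(O[Si](C)(C)C(C)(C)C)[C@@]1(C)CC[C@@](O)(C(C)C)[C@@H]1CO[Si](C)(C)C(C)(C)C | intermediate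
20 | (1R,2S,3S)-3-{1-[(TBS)oxy]prop-2-en-1-yl}-2-(hydroxymethyl)-3-methyl-1-(propan-2-yl)cyclopentan-1-ol | C=CC(O[Si](C)(C)C(C)(C)C)[C@@]1(C)CC[C@@](O)(C(C)C)[C@@H]1CO | intermediate
21 | (1R,2R,5S)-5-{1-[(TBS)oxy]prop-2-en-1-yl}-2-hydroxy-5-methyl-2-(propan-2-yl)cyclopentane-1-carbaldehyde | C=CC(O[Si](C)(C)C(C)(C)C)[C@@]1(C)CC[C@@](O)(C(C)C)[C@@H]1C=O | intermediate
22 | 3-bromo-2-methylprop-1-ene (methallyl bromide) | CC(=C)CBr | starting material
23 | methallylindium dibromide | CC(=C)C[In](Br)Br | intermediate (not isolated)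
24 | (1R,2S,3S)-3-{1-[(TBS)oxy]prop-2-en-1-yl}-2-[(1S)-1-hydroxy-3-methylbut-3-en-1-yl]-3-methyl-1-(propan-2-yl)cyclopentan-1-ol | C=CC(O[Si](C)(C)C(C)(C)C)[C@@]1(C)CC[C@@](O)(C(C)C)[C@@H]1[C@@H](O)CC(C)=C | intermediate
25 | 3,4,5-trimethoxybenzoyl chloride | COc1cc(C(=O)Cl)cc(OC)c1OC | starting material
26 | (1S)-1-[(1S,2R,5S)-5-{1-[(TBS)oxy]prop-2-en-1-yl}-2-hydroxy-5-methyl-2-(propan-2-yl)cyclopentyl]-3-methylbut-3-en-1-yl 3,4,5-trimethoxybenzoate | C=CC(O[Si](C)(C)C(C)(C)C)[C@@]1(C)CC[C@@](O)(C(C)C)[C@@H]1[C@@H](OC(=O)c2cc(OC)c(OC)c(OC)c2)CC(C)=C | intermediate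
27 | (1S)-1-[(1S,2R,5S)-2-hydroxy-5-(1-hydroxyprop-2-en-1-yl)-5-methyl-2-(propan-2-yl)cyclopentyl]-3-methylbut-3-en-1-yl 3,4,5-trimethoxybenzoate (C10 epimers) | C=CC(O)[C@@]1(C)CC[C@@](O)(C(C)C)[C@@H]1[C@@H](OC(=O)c2cc(OC)c(OC)c(OC)c2)CC(C)=C | intermediate
28 | (3R,3aS,4S,8aS)-3,8-dihydroxy-6,8a-dimethyl-3-(propan-2-yl)-1,2,3,3a,4,5,8,8a-octahydroazulen-4-yl 3,4,5-trimethoxybenzoate (C10 epimers) | COc1cc(C(=O)O[C@H]2CC(C)=CC(O)[C@@]3(C)CC[C@@](O)(C(C)C)[C@H]23)cc(OC)c1OC | intermediate
29 | (3R,3aS,4S,8aS)-3-hydroxy-6,8a-dimethyl-8-oxo-3-(propan-2-yl)-1,2,3,3a,4,5,8,8a-octahydroazulen-4-yl 3,4,5-trimethoxybenzoate | COc1cc(C(=O)O[C@H]2CC(C)=CC(=O)[C@@]3(C)CC[C@@](O)(C(C)C)[C@H]23)cc(OC)c1OC | target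

## Totals and risks
Total step count: 19. Longest linear sequence: 19 steps (1 to 29).

Risk 1, step 8: arene degradation next to a primary silyl ether and several tertiary C–H bonds. The fallback sets out from 13 and comes back at 14. It takes the ring apart reductively first.
- Birch reduction (Li, NH3/THF, t-BuOH, −78 °C) gives the cyclohexa-1,4-dienyl carbinol F1.
- Ozonolysis (O3, CH2Cl2/MeOH, −78 °C, then Me2S) cleaves both ring olefins to the β-keto aldehyde F2.
- Pinnick oxidation (NaClO2, NaH2PO4, 2-methylbut-2-ene, t-BuOH/H2O) gives the β-keto acid F3.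
- F3 loses CO2 on warming to 50 °C and leaves the methyl ketone F4.
- Haloform cleavage of this ketone, which can enolise only toward CH3 (Br2, NaOH, dioxane/H2O, 0 °C, then acidification to pH 4), returns acid 14.

Risk 2, step 15: the facial selectivity rests on a chelate to a hindered tertiary OH, and the aldehyde is crowded and sensitive. The fallback sets out from 21 and comes back at 24. It replaces substrate control by reagent control through a Brown allylboration with (−)-B-methallyldiisopinocampheylborane. The borane is made from (−)-Ipc2BOMe (derived from (+)-α-pinene) and CH2=C(CH3)CH2MgCl. It is used at 2.5 equiv in Et2O at −78 °C, with NaBO3·4H2O work-up. Through its closed chair transition state this reagent gives the (S)-carbinol with α-branched aldehydes irrespective of chelation. No new compound arises (F0).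

Risk 3, step 18: closure of a trans-fused seven-membered ring to a trisubstituted olefin from a crowded allylic alcohol, with possible isomerisation to the ethyl ketone and unequal rates for the two C10 epimers. The fallback sets out from 27 and comes back at 29. Oxidation is done first (Dess–Martin periodinane, pyridine, CH2Cl2), which gives the single, epimer-free vinyl ketone F5. The metathesis is then run on the acryloyl unit with the second-generation Hoveyda–Grubbs catalyst (10 mol %, toluene, 2 mM, 80 °C). This cannot isomerise to a saturated ketone and delivers 29 directly.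

## Further compounds
F1 | step 8 | (1R,2S,3S)-2-{[(TBS)oxy]methyl}-3-(cyclohexa-1,4-dien-1-yl)-3-methyl-1-(propan-2-yl)cyclopentan-1-ol | C1=CCC(=CC1)[C@@]2(C)CC[C@@](O)(C(C)C)[C@@H]2CO[Si](C)(C)C(C)(C)C
F2 | step 8 | 3-[(1S,2S,3R)-2-{[(TBS)oxy]methyl}-3-hydroxy-1-methyl-3-(propan-2-yl)cyclopentyl]-3-oxopropanal | O=CCC(=O)[C@@]1(C)CC[C@@](O)(C(C)C)[C@@H]1CO[Si](C)(C)C(C)(C)C
F3 | step 8 | 3-[(1S,2S,3R)-2-{[(TBS)oxy]methyl}-3-hydroxy-1-methyl-3-(propan-2-yl)cyclopentyl]-3-oxopropanoic acid | OC(=O)CC(=O)[C@@]1(C)CC[C@@](O)(C(C)C)[C@@H]1CO[Si](C)(C)C(C)(C)C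
F4 | step 8 | 1-[(1S,2S,3R)-2-{[(TBS)oxy]methyl}-3-hydroxy-1-methyl-3-(propan-2-yl)cyclopentyl]ethan-1-one | CC(=O)[C@@]1(C)CC[C@@](O)(C(C)C)[C@@H]1CO[Si](C)(C)C(C)(C)C
F0 | step 15 | none | none
F5 | step 18 | (1S)-1-[(1S,2R,5S)-5-acryloyl-2-hydroxy-5-methyl-2-(propan-2-yl)cyclopentyl]-3-methylbut-3-en-1-yl 3,4,5-trimethoxybenzoate | C=CC(=O)[C@@]1(C)CC[C@@](O)(C(C)C)[C@@H]1[C@@H](OC(=O)c2cc(OC)c(OC)c(OC)c2)CC(C)=C
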